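The disconnection is the C4–C5 bond of the 14-membered carbocycle. The run C3–O, C4 methyl carbinol, C5 methylene, E-C6=C7 alkene and C8 tertiary peroxide is the imprint of a Claisen shift of an allyl enol ether tying the C7 oxygen to C3. In one operation a dirhodium carbenoid at C3 of a diazoketone inserts into the C7 hydroxyl of a (7S,8R) vinyl carbinol and the resulting Z enol ether rearranges, joining the halves and setting the 4S carbinol, the E alkene and the C3 ketone. The precursors are a peroxyketal-protected carbinol bearing the C12 vinyl iodide and a diazoketone bearing C1, C15 and the ester; lactone closure, B-alkyl Suzuki macrocyclisation, epoxidation and unmasking follow.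

Key step: step 17

Locants C1 to C16 are cembrane locants of the target: C1 is the ring CH carrying the lactone arm, C2 a CH2, C3 the lactone O-CH, C4 the methyl carbinol, C8 the hydroperoxide carbon, C11-C12 the oxirane, C15 the lactone alpha-CH and C16 the carbonyl. The target is (1R,3R,4S,8R,11S,12S,15S), 6E.

Assumption: the (4S,5S)-2-bromo-4,5-diphenyl-1,3-bis{[3,5-bis(trifluoromethyl)phenyl]sulfonyl}-1,3,2-diazaborolidine ("(S,S)-bromoborane") is taken, by analogy with simple allyl propanoates, to lead to the 2S,3S acid 22; if the sense of induction is the opposite, the (4R,5R) reagent is used and nothing else changes.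

Step 1
Reactants: 1 pent-3-yn-1-ol
Product: 2 5-bromopent-2-yne
Conditions: CBr4, PPh3, CH2Cl2, 0 °C
Reagents that add atoms: carbon tetrabromide, BrC(Br)(Br)Br
Why: Appel bromination of a primary alcohol under neutral conditions, which leaves the internal alkyne untouched.

Step 2
Reactants: 2 5-bromopent-2-yne; 3 ethyl but-2-ynoate
Product: 7 ethyl (E)-3-methyloct-2-en-6-ynoate, via pent-3-ynylmagnesium bromide 4 (not isolated), via pent-3-ynylcopper 5 (not isolated), via alkenylcopper adduct 6 (not isolated)
Conditions: Mg, THF, 40 °C; CuBr·SMe2 (1 equiv), −40 °C; 3, −78 °C; aq. NH4Cl at −78 °C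
Reagents that add atoms: none
Why: The Grignard-derived organocopper adds syn across the ynoate (carbocupration) and cold protonation keeps the alkenylcopper geometry, so the new chain ends trans to the ester (E); this avoids a base-sensitive displacement at a homopropargylic carbon.

Step 3
Reactants: 7 ethyl (E)-3-methyloct-2-en-6-ynoate
Product: 8 (E)-3-methyloct-2-en-6-yn-1-ol
Conditions: i-Bu2AlH (2.2 equiv), CH2Cl2, −78 °C; aq. potassium sodium tartrate
Reagents that add atoms: none
Why: 1,2-Reduction of the enoate by the aluminium hydride at low temperature should give the allylic alcohol with the alkene geometry intact.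

Step 4
Reactants: 8 (E)-3-methyloct-2-en-6-yn-1-ol
Product: 10 (2E,6E)-7-iodo-3-methylocta-2,6-dien-1-ol, via alkenylzirconocene chloride 9 (not isolated)
Conditions: Cp2Zr(H)Cl (3 equiv), THF, 45 °C; I2, 0 °C
Reagents that add atoms: iodine, II
Why: Hydrozirconation adds H and Zr syn across the alkyne and excess reagent with gentle heating equilibrates zirconium to the less hindered, methyl-bearing carbon; iodinolysis with retention should give the E vinyl iodide, the trisubstituted alkene being inert.

Step 5
Reactants: 10 (2E,6E)-7-iodo-3-methylocta-2,6-dien-1-ol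
Product: 11 [(2S,3S)-3-[(3E)-4-iodopent-3-en-1-yl]-3-methyloxiran-2-yl]methanol
Conditions: Ti(OiPr)4 (10 mol%), L-(+)-DIPT (12 mol%), t-BuOOH, 4 Å sieves, CH2Cl2, −20 °C
Reagents that add atoms: tert-butyl hydroperoxide, CC(C)(C)OO
Why: Sharpless asymmetric epoxidation with the L-tartrate delivers oxygen to the face of the E allylic alcohol that gives the 2S,3S oxirane (cembrane 7S,8S); the electron-poor vinyl iodide is not epoxidised.

Step 6
Reactants: 11 [(2S,3S)-3-[(3E)-4-iodopent-3-en-1-yl]-3-methyloxiran-2-yl]methanol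
Product: 12 [(2S,3S)-3-[(3E)-4-iodopent-3-en-1-yl]-3-methyloxiran-2-yl]methyl 4-methylbenzenesulfonate
Conditions: TsCl, Et3N, DMAP (cat.), CH2Cl2, 0 °C
Reagents that add atoms: 4-toluenesulfonyl chloride, Cc1ccc(cc1)S(Cl)(=O)=O
Why: Sulfonylation of the primary alcohol installs the C6 leaving group and inductively deactivates C7 of the oxirane toward the acid-catalysed opening that follows.

Step 7
Reactants: 12 [(2S,3S)-3-[(3E)-4-iodopent-3-en-1-yl]-3-methyloxiran-2-yl]methyl 4-methylbenzenesulfonate
Product: 13 (2S,3R,6E)-3-hydroperoxy-2-hydroxy-7-iodo-3-methyloct-6-en-1-yl 4-methylbenzenesulfonate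
Conditions: anhydrous H2O2 in Et2O (10 equiv), H3PMo12O40 (3 mol%), 20 °C
Reagents that add atoms: hydrogen peroxide, OO
Why: Heteropolyacid-catalysed perhydrolysis should open the oxirane at the tertiary carbon with inversion (borderline SN1/SN2, C7 deactivated by the CH2OTs group), turning 8S into 8R while the C7 oxygen stays in place.

Step 8
Reactants: 13 (2S,3R,6E)-3-hydroperoxy-2-hydroxy-7-iodo-3-methyloct-6-en-1-yl 4-methylbenzenesulfonate
Product: 14 (2S,3R,6E)-2-hydroxy-7-iodo-3-[(2-methoxypropan-2-yl)peroxy]-3-methyloct-6-en-1-yl 4-methylbenzenesulfonate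
Conditions: 2-methoxypropene (1.05 equiv), PPTS (2 mol%), CH2Cl2, −20 °C; Et3N quench
Reagents that add atoms: 2-methoxypropene, COC(C)=C
Why: Peroxyketal formation: the more acidic and more nucleophilic hydroperoxide adds to the protonated enol ether much faster than the hindered secondary hydroxyl, and one equivalent at low temperature with an amine quench should prevent the slower ionisation that would close a 1,2,4-trioxane onto the C7 hydroxyl.

Step 9
Reactants: 14 (2S,3R,6E)-2-hydroxy-7-iodo-3-[(2-methoxypropan-2-yl)peroxy]-3-methyloct-6-en-1-yl 4-methylbenzenesulfonate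
Product: 16 (3S,4R,7E)-8-iodo-4-[(2-methoxypropan-2-yl)peroxy]-4-methylnona-1,7-dien-3-ol, via terminal oxirane 15 (not isolated)
Conditions: Me3S+ I− (5 equiv), n-BuLi (4.8 equiv), THF, −10 °C; then 14, −10 to 10 °C; aq. NH4Cl at −10 °C
Reagents that add atoms: trimethylsulfonium iodide, C[S+](C)C.[I-]
Why: The first equivalent of ylide acts as base and the C7 alkoxide closes the terminal oxirane (direct displacement of the tosylate by the ylide converges on the same product); further ylide opens it at C6 and the sulfonium salt eliminates to the vinyl group (one-carbon homologation of an epoxide to an allylic alcohol) without touching C7 or the hindered tertiary peroxyketal.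

Step 10
Reactants: 17 (Z)-but-2-ene-1,4-diol
Product: 18 (Z)-4-[(tert-butyldimethylsilyl)oxy]but-2-en-1-ol
Conditions: NaH (1.0 equiv), THF, 0 °C; TBSCl
Reagents that add atoms: tert-butyldimethylsilyl chloride, CC(C)(C)[Si](C)(C)Cl
Why: One equivalent of NaH gives the sparingly soluble monoalkoxide of the symmetrical diol, which is silylated once (monoprotection).

Step 11
Reactants: 18 (Z)-4-[(tert-butyldimethylsilyl)oxy]but-2-en-1-ol; 19 propanoyl chloride
Product: 20 (Z)-4-[(tert-butyldimethylsilyl)oxy]but-2-en-1-yl propanoate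
Conditions: pyridine, CH2Cl2, 0 °C
Reagents that add atoms: none
Why: Routine acylation of a primary allylic alcohol.

Step 12
Reactants: 20 (Z)-4-[(tert-butyldimethylsilyl)oxy]but-2-en-1-yl propanoate
Product: 22 (2S,3S)-3-{[(tert-butyldimethylsilyl)oxy]methyl}-2-methylpent-4-enoic acid, via boron enolate 21 (not isolated)
Conditions: (S,S)-bromoborane (1.2 equiv), i-Pr2NEt (1.3 equiv), CH2Cl2, −78 °C, then −20 to 4 °C; aqueous work-up
Reagents that add atoms: none
Why: Enantioselective Ireland–Claisen rearrangement: soft enolisation in CH2Cl2 with the hindered amine gives the boron enolate with methyl cis to O–B, the C2-symmetric boron ligand selects the enolate face, and the chair with methyl equatorial and the Z-alkene substituent axial gives the anti acid, setting cembrane C1 and C15 together.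

Step 13
Reactants: 22 (2S,3S)-3-{[(tert-butyldimethylsilyl)oxy]methyl}-2-methylpent-4-enoic acid
Product: 23 methyl (2S,3S)-3-{[(tert-butyldimethylsilyl)oxy]methyl}-2-methylpent-4-enoate
Conditions: MeI, K2CO3, DMF, 20 °C
Reagents that add atoms: iodomethane, CI
Why: O-Alkylation of the carboxylate under weakly basic conditions that do not epimerise the alpha centre.

Step 14
Reactants: 23 methyl (2S,3S)-3-{[(tert-butyldimethylsilyl)oxy]methyl}-2-methylpent-4-enoate
Product: 24 methyl (2S,3S)-3-(bromomethyl)-2-methylpent-4-enoate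
Conditions: Ph3PBr2 (1.5 equiv), CH2Cl2, 20 °C
Reagents that add atoms: triphenylphosphine dibromide, BrP(Br)(c1ccccc1)(c1ccccc1)c1ccccc1
Why: The dibromophosphorane converts the silyl ether directly into the bromide through an oxyphosphonium salt (SN2 by bromide), so that no free gamma-hydroxy ester, which would lactonise, is ever present.

Step 15
Reactants: 24 methyl (2S,3S)-3-(bromomethyl)-2-methylpent-4-enoate; 25 pentane-2,4-dione
Product: 26 methyl (2S,3S)-5-acetyl-3-ethenyl-2-methyl-6-oxoheptanoate
Conditions: K2CO3, NaI (0.2 equiv), acetone, reflux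
Reagents that add atoms: none
Why: C-Alkylation of the soft diketone enolate by the primary halide (iodide formed in situ by Finkelstein exchange); the weak base should neither eliminate HBr nor epimerise the ester alpha centre.

Step 16
Reactants: 26 methyl (2S,3S)-5-acetyl-3-ethenyl-2-methyl-6-oxoheptanoate
Product: 27 methyl (2S,3S)-5-diazo-3-ethenyl-2-methyl-6-oxoheptanoate
Conditions: 4-acetamidobenzenesulfonyl azide, DBU, MeCN, 0 to 20 °C
Reagents that add atoms: 4-acetamidobenzenesulfonyl azide, CC(=O)Nc1ccc(cc1)S(=O)(=O)N=[N+]=[N-]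
Why: Deacylative diazo transfer: the enolate adds to the sulfonyl azide and the triazene collapses with transfer of one acetyl group to the sulfonamide nitrogen, which places the diazo group exactly on C3 next to the remaining acetyl (C4 and its methyl).

Step 17
Reactants: 16 (3S,4R,7E)-8-iodo-4-[(2-methoxypropan-2-yl)peroxy]-4-methylnona-1,7-dien-3-ol; 27 methyl (2S,3S)-5-diazo-3-ethenyl-2-methyl-6-oxoheptanoate
Product: 29 methyl (2S,3S,6S,8E,10R,13E)-3-ethenyl-6-hydroxy-14-iodo-10-[(2-methoxypropan-2-yl)peroxy]-2,6,10-trimethyl-5-oxopentadeca-8,13-dienoate, via Z enol ether 28 (not isolated)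
Conditions: Rh2(O2CCPh3)4 (2 mol%), CH2Cl2, −40 °C, 27 (1.6 equiv) added over 4 h to 16 (1 M); then 25 to 40 °C
Reagents that add atoms: none
Why: Proposed new method: the hindered dirhodium triphenylacetate turns 27 into a carbenoid at C3 that should be captured by the C7 hydroxyl of 16 faster than it shifts a C2 hydride, proton transfer within the oxonium ylide to the C4 carbonyl oxygen gives the Z enol ether 28, and on warming 28 undergoes a Claisen [3,3] shift (C4–C5 formed, C7–O broken) before it can tautomerise. The closest known reaction type is the dirhodium-catalysed O–H insertion/Claisen sequence of alpha-diazoketones and alpha-diazo-beta-ketoesters with enantioenriched secondary allylic alcohols; new here are a diazo carbon carrying a CH2 group with migratable hydrogens and a peroxyketal beside the carbinol. No ring is closed, the only cyclic array being the six-membered chair transition state. The 4S centre is controlled by the 7S carbinol through that chair, with the quaternary C8 substituent equatorial and the enol hydroxyl axial (fixed by the Z geometry), which also makes the new C6–C7 alkene E. The step needs O–H capture to beat 1,2-hydride shift, cyclopropanation and ylide formation at the ester carbonyl, which the bulky catalyst, the low temperature and slow addition of excess 27 into concentrated 16 should secure; the neutral, non-reducing medium spares the tertiary peroxyketal and the vinyl iodide.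

Step 18
Reactants: 29 methyl (2S,3S,6S,8E,10R,13E)-3-ethenyl-6-hydroxy-14-iodo-10-[(2-methoxypropan-2-yl)peroxy]-2,6,10-trimethyl-5-oxopentadeca-8,13-dienoate
Product: 31 (3S,4S,6R)-4-ethenyl-6-[(2S,4E,6R,9E)-2-hydroxy-10-iodo-6-[(2-methoxypropan-2-yl)peroxy]-6-methylundeca-4,9-dien-2-yl]-3-methyloxan-2-one, via dihydroxy ester 30 (not isolated)
Conditions: (S)-2-methyl-CBS-oxazaborolidine (0.3 equiv), catecholborane (3 equiv), toluene, −78 to −40 °C; MeOH, aq. NaHCO3; then DBU (0.2 equiv), CH2Cl2, 20 °C
Reagents that add atoms: none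
Why: CBS reduction under reagent control treats the fully substituted C4 side as the large group, so the (S)-catalyst should deliver hydride to the face giving 3R (chelation through the C4 borate acts in the same sense); catecholborane at low temperature leaves alkenes, ester and peroxyketal alone, and DBU then closes the delta-lactone (acyl transfer to the C3 hydroxyl), in which the C15 methyl and both other ring substituents are equatorial.

Step 19
Reactants: 31 (3S,4S,6R)-4-ethenyl-6-[(2S,4E,6R,9E)-2-hydroxy-10-iodo-6-[(2-methoxypropan-2-yl)peroxy]-6-methylundeca-4,9-dien-2-yl]-3-methyloxan-2-one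
Product: 33 bicyclic lactone with the 14-membered carbocycle closed: (1R,3R,4S,8R,15S), E-C6=C7 and E-C11=C12 alkenes, free C4 hydroxyl, C8 (2-methoxypropan-2-yl)peroxy group, via B-alkyl borane 32 (not isolated)
Conditions: 9-BBN (2.2 equiv), THF, 20 °C; then slow addition to Pd(dppf)Cl2 (20 mol%), AsPh3 (20 mol%), Cs2CO3 (3 equiv), DMF–THF–H2O, 1 mM, 45 °C
Reagents that add atoms: none
Why: 9-BBN hydroborates only the monosubstituted alkene at its terminus (one further equivalent is allowed for the C4 hydroxyl), and slow addition to zerovalent palladium at high dilution should effect the intramolecular B-alkyl Suzuki coupling at C12–C13 with retention of the vinyl iodide geometry; peroxyketals are known to tolerate palladium-catalysed couplings.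

Step 20
Reactants: 33 bicyclic lactone with E-C11=C12 alkene and C8 peroxyketal
Product: 34 (11S,12S)-epoxide of 33: (1R,3R,4S,8R,11S,12S,15S), 6E, C8 (2-methoxypropan-2-yl)peroxy group
Conditions: 1,2:4,5-di-O-isopropylidene-L-erythro-2,3-hexodiulo-2,6-pyranose (from L-sorbose, 1.5 equiv), KHSO5 (as Oxone), NaHCO3, MeCN–H2O, 0 °C, pH about 8
Reagents that add atoms: potassium peroxymonosulfate, [K+].[O-]S(=O)(=O)OO
Why: Shi epoxidation: the dioxirane of the L-series ketone should attack the electron-rich trisubstituted alkene through the spiro transition state on the face that gives 11S,12S, the C6–C7 alkene being shielded by the quaternary C8 centre and deactivated by the peroxyketal; the near-neutral buffer protects the lactone.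

Step 21
Reactants: 34 (11S,12S)-epoxide with C8 peroxyketal
Product: 35 CNP0297487.3, the (1R,3R,4S,8R,11S,12S,15S)-6E bicyclic lactone with 4-hydroxy, 8-hydroperoxy and 11,12-epoxy groups
Conditions: PPTS (10 mol%), MeOH, 0 °C, 20 min; solid NaHCO3, neutral work-up
Reagents that add atoms: none
Why: Mild acid-catalysed transketalisation to methanol removes the 2-methoxyprop-2-yl group from the peroxide; short contact at 0 °C should spare the trisubstituted oxirane and the tertiary allylic hydroperoxide.

Compound list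
1 | pent-3-yn-1-ol | CC#CCCO | starting material
2 | 5-bromopent-2-yne | CC#CCCBr | intermediate
3 | ethyl but-2-ynoate | CC#CC(=O)OCC | starting material
4 | pent-3-ynylmagnesium bromide | CC#CCC[Mg]Br | intermediate
5 | pent-3-ynylcopper (monovalent copper, as its MgBr2 complex) | CC#CCC[Cu] | intermediate
6 | ethyl (Z)-2-cuprio-3-methyloct-2-en-6-ynoate (alkenylcopper adduct) | CCOC(=O)/C([Cu])=C(\C)CCC#CC | intermediate
7 | ethyl (E)-3-methyloct-2-en-6-ynoate | CCOC(=O)/C=C(\C)CCC#CC | intermediate
8 | (E)-3-methyloct-2-en-6-yn-1-ol | CC#CCC/C(C)=C/CO | intermediate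
9 | alkenylzirconocene chloride from 8 (Zr on the methyl-bearing alkene carbon, syn to H; hydroxyl held as its zirconocene alkoxide) | C/C(=C\CC/C(C)=C/CO[Zr](Cl)(C1C=CC=C1)C1C=CC=C1)[Zr](Cl)(C1C=CC=C1)C1C=CC=C1 | intermediate
10 | (2E,6E)-7-iodo-3-methylocta-2,6-dien-1-ol | C/C(I)=C\CC/C(C)=C/CO | intermediate
11 | [(2S,3S)-3-[(3E)-4-iodopent-3-en-1-yl]-3-methyloxiran-2-yl]methanol | OC[C@@H]1O[C@@]1(C)CC/C=C(\C)I | intermediate
12 | [(2S,3S)-3-[(3E)-4-iodopent-3-en-1-yl]-3-methyloxiran-2-yl]methyl 4-methylbenzenesulfonate | Cc1ccc(cc1)S(=O)(=O)OC[C@@H]1O[C@@]1(C)CC/C=C(\C)I | intermediate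
13 | (2S,3R,6E)-3-hydroperoxy-2-hydroxy-7-iodo-3-methyloct-6-en-1-yl 4-methylbenzenesulfonate | Cc1ccc(cc1)S(=O)(=O)OC[C@H](O)[C@](C)(OO)CC/C=C(\C)I | intermediate
14 | (2S,3R,6E)-2-hydroxy-7-iodo-3-[(2-methoxypropan-2-yl)peroxy]-3-methyloct-6-en-1-yl 4-methylbenzenesulfonate | Cc1ccc(cc1)S(=O)(=O)OC[C@H](O)[C@](C)(OOC(C)(C)OC)CC/C=C(\C)I | intermediate
15 | (2S)-2-[(2R,5E)-6-iodo-2-[(2-methoxypropan-2-yl)peroxy]hept-5-en-2-yl]oxirane | C1O[C@@H]1[C@](C)(OOC(C)(C)OC)CC/C=C(\C)I | intermediate
16 | (3S,4R,7E)-8-iodo-4-[(2-methoxypropan-2-yl)peroxy]-4-methylnona-1,7-dien-3-ol (cembrane 7S,8R) | C=C[C@H](O)[C@](C)(OOC(C)(C)OC)CC/C=C(\C)I | intermediate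
17 | (Z)-but-2-ene-1,4-diol | OC/C=C\CO | starting material
18 | (Z)-4-[(tert-butyldimethylsilyl)oxy]but-2-en-1-ol | OC/C=C\CO[Si](C)(C)C(C)(C)C | intermediate
19 | propanoyl chloride | CCC(=O)Cl | starting material
20 | (Z)-4-[(tert-butyldimethylsilyl)oxy]but-2-en-1-yl propanoate | CCC(=O)OC/C=C\CO[Si](C)(C)C(C)(C)C | intermediate
21 | boron enolate of 20 on the (4S,5S)-diazaborolidine, methyl cis to O–B | C/C=C(/OC/C=C\CO[Si](C)(C)C(C)(C)C)OB1N(S(=O)(=O)c2cc(C(F)(F)F)cc(C(F)(F)F)c2)[C@@H](c2ccccc2)[C@H](c2ccccc2)N1S(=O)(=O)c1cc(C(F)(F)F)cc(C(F)(F)F)c1 | intermediate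
22 | (2S,3S)-3-{[(tert-butyldimethylsilyl)oxy]methyl}-2-methylpent-4-enoic acid | OC(=O)[C@@H](C)[C@H](C=C)CO[Si](C)(C)C(C)(C)C | intermediate
23 | methyl (2S,3S)-3-{[(tert-butyldimethylsilyl)oxy]methyl}-2-methylpent-4-enoate | COC(=O)[C@@H](C)[C@H](C=C)CO[Si](C)(C)C(C)(C)C | intermediate
24 | methyl (2S,3S)-3-(bromomethyl)-2-methylpent-4-enoate | COC(=O)[C@@H](C)[C@H](C=C)CBr | intermediate
25 | pentane-2,4-dione | CC(=O)CC(C)=O | starting material
26 | methyl (2S,3S)-5-acetyl-3-ethenyl-2-methyl-6-oxoheptanoate | COC(=O)[C@@H](C)[C@H](C=C)CC(C(C)=O)C(C)=O | intermediate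
27 | methyl (2S,3S)-5-diazo-3-ethenyl-2-methyl-6-oxoheptanoate | COC(=O)[C@@H](C)[C@H](C=C)CC(=[N+]=[N-])C(C)=O | intermediate
28 | methyl (2S,3S,5Z)-3-ethenyl-6-hydroxy-5-{[(3S,4R,7E)-8-iodo-4-[(2-methoxypropan-2-yl)peroxy]-4-methylnona-1,7-dien-3-yl]oxy}-2-methylhept-5-enoate | COC(=O)[C@@H](C)[C@H](C=C)C/C(O[C@@H](C=C)[C@](C)(OOC(C)(C)OC)CC/C=C(\C)I)=C(\C)O | intermediate
29 | methyl (2S,3S,6S,8E,10R,13E)-3-ethenyl-6-hydroxy-14-iodo-10-[(2-methoxypropan-2-yl)peroxy]-2,6,10-trimethyl-5-oxopentadeca-8,13-dienoate (cembrane 4S, 8R) | COC(=O)[C@@H](C)[C@H](C=C)CC(=O)[C@@](C)(O)C/C=C/[C@](C)(OOC(C)(C)OC)CC/C=C(\C)I | intermediate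
30 | methyl (2S,3S,5R,6S,8E,10R,13E)-3-ethenyl-5,6-dihydroxy-14-iodo-10-[(2-methoxypropan-2-yl)peroxy]-2,6,10-trimethylpentadeca-8,13-dienoate | COC(=O)[C@@H](C)[C@H](C=C)C[C@@H](O)[C@@](C)(O)C/C=C/[C@](C)(OOC(C)(C)OC)CC/C=C(\C)I | intermediate
31 | (3S,4S,6R)-4-ethenyl-6-[(2S,4E,6R,9E)-2-hydroxy-10-iodo-6-[(2-methoxypropan-2-yl)peroxy]-6-methylundeca-4,9-dien-2-yl]-3-methyloxan-2-one | C[C@@H]1C(=O)O[C@H](C[C@H]1C=C)[C@@](C)(O)C/C=C/[C@](C)(OOC(C)(C)OC)CC/C=C(\C)I | intermediate
32 | 9-BBN adduct of 31 (boron on C13) | C[C@@H]1C(=O)O[C@H](C[C@H]1CCB1C2CCCC1CCC2)[C@@](C)(O)C/C=C/[C@](C)(OOC(C)(C)OC)CC/C=C(\C)I | intermediate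
33 | bicyclic lactone, 14-membered carbocycle, (1R,3R,4S,8R,15S), 6E, 11E, C8 (2-methoxypropan-2-yl)peroxy | C[C@@H]1C(=O)O[C@@H]2C[C@H]1CC/C(C)=C/CC[C@@](C)(OOC(C)(C)OC)/C=C/C[C@]2(C)O | intermediate
34 | (11S,12S)-epoxide of 33, peroxide still protected | C[C@@H]1C(=O)O[C@@H]2C[C@H]1CC[C@]1(C)O[C@H]1CC[C@@](C)(OOC(C)(C)OC)/C=C/C[C@]2(C)O | intermediate
35 | CNP0297487.3, (1R,3R,4S,8R,11S,12S,15S), 6E | C[C@@H]1C(=O)O[C@@H]2C[C@H]1CC[C@]1(C)O[C@H]1CC[C@@](C)(OO)/C=C/C[C@]2(C)O | target

Total step count: 21. Longest linear sequence: 14 steps (steps 1 to 9, then 17 to 21).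

Steps most likely to fail

Step 17. Capture of the carbenoid by the hindered C7 hydroxyl may lose to the 1,2-hydride shift, or the enol may tautomerise before it rearranges, so that the sequence stalls at the ether. The fallback sets out from 16 and 27, returns at 29, and separates the two events with known reactions. Copper carbenoids of alpha-alkyl diazocarbonyl compounds are known to insert into alcohols with little hydride shift, so Cu(MeCN)4PF6 in CH2Cl2 at 20 °C is used to make the alpha-allyloxy ketone methyl (2S,3S)-3-ethenyl-5-{[(3S,4R,7E)-8-iodo-4-[(2-methoxypropan-2-yl)peroxy]-4-methylnona-1,7-dien-3-yl]oxy}-2-methyl-6-oxoheptanoate F1 on purpose, as a mixture at the ether-bearing carbon that does not matter. F1 is then enolised toward the oxygen-bearing carbon with KH and 18-crown-6 in THF at −20 °C. The chelated potassium enolate, with enolate and ether oxygens cis as in 28, should undergo the known anionic [3,3] shift of alpha-allyloxy ketone enolates through the same chair and give 29 after a cold buffered quench.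

Step 19. The lactone-bridged seco compound may be unable to bring C12 and C13 together, so that oligomerisation and protodeboronation win, or the lactone may open under the aqueous base. The fallback sets out from 30 (isolated after the reduction of step 18, before DBU), returns at 33, and closes the carbocycle before the lactone exists. TESCl and imidazole in DMF protect the secondary hydroxyl to give the silyl ether methyl (2S,3S,5R,6S,8E,10R,13E)-3-ethenyl-6-hydroxy-14-iodo-10-[(2-methoxypropan-2-yl)peroxy]-2,6,10-trimethyl-5-[(triethylsilyl)oxy]pentadeca-8,13-dienoate F2. The flexible, base-stable F2 is cyclised with 9-BBN and the same Pd(dppf)Cl2, AsPh3 and Cs2CO3 conditions to the 14-membered carbocyclic ester F3, which carries the (S)-1-methoxy-1-oxopropan-2-yl arm on C1 and has 3R OSiEt3, 4S, 6E, 8R and 11E. TBAF in THF then frees the C3 oxygen, which closes the delta-lactone to 33.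

Step 9. The lithium alkoxide at C7 sits next to the O–O bond and may fragment the C7–C8 bond with loss of the peroxide, or the ylide may attack a peroxide oxygen. The fallback sets out from 12, returns at 16, and runs the ylide chemistry before any peroxide is present. Dimethylsulfonium methylide (3 equiv, THF, −10 °C) homologates the primary sulfonate to the alkene, a known reaction of primary sulfonates, and gives the vinyl oxirane (2S,3S)-3-ethenyl-2-[(3E)-4-iodopent-3-en-1-yl]-2-methyloxirane F4. Perhydrolysis with anhydrous H2O2 and H3PMo12O40 in Et2O opens F4 at the tertiary carbon with inversion to (3S,4R,7E)-4-hydroperoxy-8-iodo-4-methylnona-1,7-dien-3-ol F5; competing attack at the allylic carbon has to be watched. F5 is capped with 2-methoxypropene and PPTS as in step 8 to give 16.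

Further compounds
F1 | step 17 | methyl (2S,3S)-3-ethenyl-5-{[(3S,4R,7E)-8-iodo-4-[(2-methoxypropan-2-yl)peroxy]-4-methylnona-1,7-dien-3-yl]oxy}-2-methyl-6-oxoheptanoate (both C5 epimers) | COC(=O)[C@@H](C)[C@H](C=C)CC(O[C@@H](C=C)[C@](C)(OOC(C)(C)OC)CC/C=C(\C)I)C(C)=O
F2 | step 19 | methyl (2S,3S,5R,6S,8E,10R,13E)-3-ethenyl-6-hydroxy-14-iodo-10-[(2-methoxypropan-2-yl)peroxy]-2,6,10-trimethyl-5-[(triethylsilyl)oxy]pentadeca-8,13-dienoate | COC(=O)[C@@H](C)[C@H](C=C)C[C@@H](O[Si](CC)(CC)CC)[C@@](C)(O)C/C=C/[C@](C)(OOC(C)(C)OC)CC/C=C(\C)I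
F3 | step 19 | methyl (2S)-2-[14-membered carbocycle]propanoate: cembrane (1R,3R,4S,8R), 6E, 11E, 3-triethylsilyloxy, 4-hydroxy, 8-[(2-methoxypropan-2-yl)peroxy] | COC(=O)[C@@H](C)[C@H]1C[C@@H](O[Si](CC)(CC)CC)[C@@](C)(O)C/C=C/[C@](C)(OOC(C)(C)OC)CC/C=C(\C)CC1
F4 | step 9 | (2S,3S)-3-ethenyl-2-[(3E)-4-iodopent-3-en-1-yl]-2-methyloxirane | C=C[C@@H]1O[C@@]1(C)CC/C=C(\C)I
F5 | step 9 | (3S,4R,7E)-4-hydroperoxy-8-iodo-4-methylnona-1,7-dien-3-ol | C=C[C@H](O)[C@](C)(OO)CC/C=C(\C)I
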